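**Retrosynthetic overview**

- Glyceride: the glycerol C3–O(acyl) bond is cut to give ent‑labd‑8‑en‑15‑oic acid and (S)‑glycidyl acetate. The carboxylic acid opens the terminal epoxide carbon; glycerol C2 comes from (R)‑glycidol.
- Decalin: the C4–C5 and C9–C10 bonds are cut to give open‑chain (3R,6E,10E)‑3,7,11,15‑tetramethylhexadeca‑6,10,14‑trienoic acid. One enantioselective proton‑initiated cation–olefin cascade closes ring A first (sets C5), then ring B (sets C10), and ends by loss of H‑9 to the Δ8(9) olefin, as a diterpene cyclase does with a geranylgeranyl chain.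
- C13 stereocentre: enantioconvergent organocatalytic conjugate reduction of geranylgeranial (2E/2Z mixture), then aldehyde to acid.
- C20 chain: (6E,10E)‑geranyllinalool by oxidative 1,3‑transposition.

Assumption: the target is read as 1‑O‑acetyl‑3‑O‑[(5R,10R,13R)‑labd‑8‑en‑15‑oyl]‑sn‑glycerol (glycerol C2 = R, ent‑labdane series), and commercial geranyllinalool is taken as its (6E,10E) isomer (racemic at C3, a centre erased in step 1).

**Step 1**
Reactants: 1 (6E,10E)‑geranyllinalool
Product: 2 geranylgeranial (2E/2Z mixture; 6E,10E)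
Conditions: pyridinium chlorochromate [C5H5NH][CrO3Cl] (2.5 equiv), Celite, CH2Cl2, rt, 5 h
Reagents that add atoms: pyridinium chlorochromate, [O-][Cr](=O)(=O)Cl.c1cc[nH+]cc1 (an oxo oxygen becomes the aldehyde oxygen)
Why: Babler–Dauben oxidative 1,3‑transposition, in which the tertiary allylic chromate ester of hexavalent chromium undergoes a [3,3] shift to the primary allylic chromate that is oxidised to the enal; no stereocentre is formed and the 2E/2Z ratio is irrelevant for step 2.

**Step 2**
Reactants: 2 geranylgeranial (2E/2Z mixture)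
Product: 3 (3R,6E,10E)‑3,7,11,15‑tetramethylhexadeca‑6,10,14‑trienal
Conditions: morpholinium salt of (R)‑TRIP [(R)‑3,3'‑bis(2,4,6‑triisopropylphenyl)‑1,1'‑binaphthyl‑2,2'‑diyl hydrogen phosphate] (20 mol %), diethyl 2,6‑dimethyl‑1,4‑dihydropyridine‑3,5‑dicarboxylate (1.1 equiv), THF, rt, 24 h
Reagents that add atoms: none
Why: Asymmetric counteranion‑directed iminium transfer hydrogenation (organocatalytic conjugate reduction), in which the 2E and 2Z iminium ions interconvert faster than hydride transfer so both isomers converge on the (3R) aldehyde, as citral gives (R)‑citronellal and farnesal gives (R)‑dihydrofarnesal with this salt, while the isolated trisubstituted olefins are untouched.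

**Step 3**
Reactants: 3 (3R,6E,10E)‑3,7,11,15‑tetramethylhexadeca‑6,10,14‑trienal
Product: 4 (3R,6E,10E)‑3,7,11,15‑tetramethylhexadeca‑6,10,14‑trienoic acid
Conditions: NaClO2 (1.5 equiv), NaH2PO4 (1.5 equiv), 2‑methyl‑2‑butene (10 equiv), t‑BuOH/H2O 4:1, 0 °C → rt, 2 h
Reagents that add atoms: sodium chlorite, [Na+].[O-]Cl=O
Why: Pinnick (Lindgren–Kraus) oxidation, in which the hypochlorite by‑product is scavenged so the three trisubstituted olefins survive, and the β‑stereocentre cannot epimerise.

**Step 4**
Reactants: 4 (3R,6E,10E)‑3,7,11,15‑tetramethylhexadeca‑6,10,14‑trienoic acid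
Product: 6 (5R,10R,13R)‑labd‑8‑en‑15‑oic acid, via monocyclic diene acid 5 (not isolated)
Conditions: (S)‑2'‑(2‑fluorobenzyloxy)‑1,1'‑binaphthalen‑2‑ol (2.2 equiv), SnCl4 (2.0 equiv), toluene, −78 °C, 48 h; silica plug (ligand recovered), crude carried on; then BF3·OEt2 (2 equiv), EtNO2, −20 °C → rt; AgNO3–silica chromatography
Reagents that add atoms: none
Why: Proposed new method: the SnCl4‑activated phenolic proton of the (S)‑binaphthol mono‑ether (a chiral Lewis acid‑assisted Brønsted acid) protonates the terminal isopropylidene on one face while the 10,11‑olefin closes ring A through a chair (setting C5 as R), the tertiary C10 cation is attacked anti by the 6,7‑olefin to close ring B trans (setting C10 as R), and under the equilibrating BF3 stage the C8 cation loses H‑9 to the most substituted Δ8(9) olefin while monocyclic olefin 5 is re‑protonated into the same cation, the closest known reactions being the SnCl4–binaphthol cyclisations of homofarnesic acid to sclareolide and of homo(polyprenyl)arenes completed with BF3·OEt2 in a nitroalkane, with C13 a spectator.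

**Step 5**
Reactants: 7 (R)‑glycidol
Product: 8 (S)‑glycidyl acetate
Conditions: Ac2O (1.1 equiv), Et3N (1.2 equiv), DMAP (2 mol %), CH2Cl2, 0 °C, 1 h; bulb‑to‑bulb distillation
Reagents that add atoms: acetic anhydride, CC(=O)OC(C)=O
Why: DMAP‑catalysed O‑acetylation of the primary alcohol leaves the epoxide stereocentre untouched, and the descriptor changes from R to S only because the CIP priorities of the two CH2 arms swap.

**Step 6**
Reactants: 6 (5R,10R,13R)‑labd‑8‑en‑15‑oic acid; 8 (S)‑glycidyl acetate (1.5 equiv)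
Product: 9 1‑O‑acetyl‑3‑O‑[(5R,10R,13R)‑labd‑8‑en‑15‑oyl]‑sn‑glycerol (target)
Conditions: rac‑trans‑[N,N'‑bis(3,5‑di‑tert‑butylsalicylidene)‑1,2‑cyclohexanediamino]cobalt, C36H52CoN2O2 (3 mol %, divalent cobalt precatalyst stirred with 6 in air to give the trivalent cobalt carboxylate), iPr2NEt (1.0 equiv), TBME, rt, 16 h
Reagents that add atoms: none
Why: Cobalt–salen‑catalysed carboxylic acid opening of a terminal epoxide (Jacobsen‑type ring opening, as used for fatty acids and glycidyl derivatives) occurs at the unsubstituted CH2, so the epoxide carbinol carbon becomes glycerol C2 with its configuration retained (2R by priority change) and the mild room‑temperature conditions suppress acyl migration.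

**Compound list**

1 | (6E,10E)‑geranyllinalool, (6E,10E)‑3,7,11,15‑tetramethylhexadeca‑1,6,10,14‑tetraen‑3‑ol (racemic) | C=CC(C)(O)CC/C=C(\C)CC/C=C(\C)CCC=C(C)C | starting material
2 | geranylgeranial, (6E,10E)‑3,7,11,15‑tetramethylhexadeca‑2,6,10,14‑tetraenal, 2E/2Z mixture | O=CC=C(C)CC/C=C(\C)CC/C=C(\C)CCC=C(C)C | intermediate
3 | (3R,6E,10E)‑3,7,11,15‑tetramethylhexadeca‑6,10,14‑trienal | O=CC[C@H](C)CC/C=C(\C)CC/C=C(\C)CCC=C(C)C | intermediate
4 | (3R,6E,10E)‑3,7,11,15‑tetramethylhexadeca‑6,10,14‑trienoic acid | OC(=O)C[C@H](C)CC/C=C(\C)CC/C=C(\C)CCC=C(C)C | intermediate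
5 | (3R,6E)‑3,7‑dimethyl‑9‑[(1R)‑2,6,6‑trimethylcyclohex‑2‑en‑1‑yl]non‑6‑enoic acid (ring A closed; representative of the monocyclic olefin isomers) | OC(=O)C[C@H](C)CC/C=C(\C)CC[C@H]1C(C)=CCCC1(C)C | intermediate (not isolated)
6 | (5R,10R,13R)‑labd‑8‑en‑15‑oic acid, (3R)‑3‑methyl‑5‑[(4aR,8aR)‑2,5,5,8a‑tetramethyl‑3,4,4a,5,6,7,8,8a‑octahydronaphthalen‑1‑yl]pentanoic acid | OC(=O)C[C@H](C)CCC1=C(C)CC[C@@H]2C(C)(C)CCC[C@@]12C | intermediate
7 | (R)‑glycidol | OC[C@@H]1CO1 | starting material
8 | (S)‑glycidyl acetate | CC(=O)OC[C@@H]1CO1 | intermediate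
9 | (2R)‑3‑acetoxy‑2‑hydroxypropyl (3R)‑3‑methyl‑5‑[(4aR,8aR)‑2,5,5,8a‑tetramethyl‑3,4,4a,5,6,7,8,8a‑octahydronaphthalen‑1‑yl]pentanoate | CC(=O)OC[C@@H](O)COC(=O)C[C@H](C)CCC1=C(C)CC[C@@H]2C(C)(C)CCC[C@@]12C | target

**Totals**

Total steps: 6. Longest linear sequence: 5 (steps 1, 2, 3, 4, 6; step 5 is a one‑step side branch).

**Steps most likely to fail, with fallbacks**

Step 4 is the main risk, for three reasons.
- Enantiofacial control of such cyclisations is typically about 88:12 to 95:5. Because C13 is already fixed, the minor sense appears as the (5S,10S,13R) diastereomer. It would have to be removed by crystallising 6 as an amine salt.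
- The free carboxylic acid can act as an achiral proton source with SnCl4.
- Proton loss can give Δ7 and Δ8(17) isomers. AgNO3–silica separates these from the tetrasubstituted olefin, and catalytic HI in benzene at 80 °C re‑equilibrates them to 6.

The (S)‑ligand is chosen as the mirror image of the (R)‑ligand that, as I recall, gives the natural normal‑series products such as (−)‑ambrox; this should be confirmed before committing material.

Fallback for step 4: from 4, change the initiator from a proton to a chiral iodonium. N‑iodosuccinimide with a stoichiometric binaphthol‑derived phosphoramidite promoter (the antipode leading to the ent series), toluene, −40 °C, effects enantioselective iodo‑cyclisation at the terminal olefin. The same BF3·OEt2/EtNO2 stage completes ring B and gives (13R)‑3‑iodo‑ent‑labd‑8‑en‑15‑oic acid F1 (iodine equatorial, cis to the C10 methyl). Bu3SnH, AIBN, toluene, 80 °C then removes the iodine and returns to 6.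

Step 6 is the second risk. Attack at the internal epoxide carbon, acetyl migration to the 2‑position, or a sluggish catalyst with this lipophilic acid would each lower the yield.

Fallback for step 6: from 6, build the glyceride stepwise from a protected glycerol. EDC·HCl, DMAP and (S)‑solketal in CH2Cl2 give [(4R)‑2,2‑dimethyl‑1,3‑dioxolan‑4‑yl]methyl (5R,10R,13R)‑labd‑8‑en‑15‑oate F2. Dowex 50W (H+ form), MeOH, rt removes the acetonide to give 3‑O‑[(5R,10R,13R)‑labd‑8‑en‑15‑oyl]‑sn‑glycerol F3. Selective acetylation of the primary hydroxyl (AcCl, 2,4,6‑collidine, CH2Cl2, −78 °C) then gives 9.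

Step 1 is the third risk. Hexavalent chromium can also attack the bishomoallylic 6,7‑olefin of 1 to give tetrahydrofuran by‑products, and yields of enals from acyclic vinyl carbinols are moderate.

Fallback for step 1: from 1, separate transposition from oxidation. Ph3SiOReO3 (2 mol %), Et2O, 0 °C isomerises the tertiary allylic alcohol to geranylgeraniol (2E/2Z mixture) F4. MnO2, CH2Cl2, rt then oxidises the primary allylic alcohol and returns to 2.

**Further compounds**

F1 | step 4 | (13R)‑3‑iodo‑ent‑labd‑8‑en‑15‑oic acid (iodine equatorial, cis to the C10 methyl) | OC(=O)C[C@H](C)CCC1=C(C)CC[C@@H]2C(C)(C)[C@H](I)CC[C@@]12C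
F2 | step 6 | [(4R)‑2,2‑dimethyl‑1,3‑dioxolan‑4‑yl]methyl (5R,10R,13R)‑labd‑8‑en‑15‑oate | O=C(OC[C@H]1COC(C)(C)O1)C[C@H](C)CCC2=C(C)CC[C@@H]3C(C)(C)CCC[C@@]23C
F3 | step 6 | 3‑O‑[(5R,10R,13R)‑labd‑8‑en‑15‑oyl]‑sn‑glycerol, (2R)‑2,3‑dihydroxypropyl ester | OC[C@@H](O)COC(=O)C[C@H](C)CCC1=C(C)CC[C@@H]2C(C)(C)CCC[C@@]12C
F4 | step 1 | geranylgeraniol, (6E,10E)‑3,7,11,15‑tetramethylhexadeca‑2,6,10,14‑tetraen‑1‑ol, 2E/2Z mixture | OCC=C(C)CC/C=C(\C)CC/C=C(\C)CCC=C(C)C
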